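**Retrosynthetic overview**

1. The three esters go on last (two angelates on the ring diol, the acetate on the side-chain carbinol). The side-chain carbinol carbon and its bond to the alkene carbon come from a lithiation–borylation of a ring-bound alkenyl pinacol boronate with a sparteine-ligated α-lithiated homoprenyl benzoate.
2. Key disconnection: the cyclohexane C–C bond between the ring CH that bears the side chain and the neighbouring acyloxy-bearing ring CH. Enabling feature: this ring C–O carbon, the adjacent ring CH and the exocyclic C(=CH2) on it form a 2-substituted homoallylic alcohol, O–CH–CH–C(=CH2), the retron of aldehyde + allene + boryl-copper.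
3. Precursor: an acyclic C10 α-silyloxy epoxy allenyl aldehyde. One copper-catalysed borylative cyclisation should close the carbocycle, set both new ring stereocentres, create the exocyclic methylene and place boron on the carbon that must receive the side chain.
4. The aldehyde comes from a (Z)-allylic diol by hydroxyl-directed epoxidation; the (Z)-alkene comes from a Wittig reaction of an (S)-glycerate-derived α-alkoxy methyl ketone with a penta-3,4-dienyl ylide.
5. Ring order: oxirane first, on the open chain (step 8); cyclohexane last (step 11).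

Key step: step 11

Locants used in the text: C1 = ring CH bearing the side chain, C2 = ring CH2, C3 and C4 = oxirane carbons (C4 carries the methyl group), C5 and C6 = oxygen-bearing ring carbons (C6 next to C1), C7 = side-chain carbon bearing =CH2, C8 = side-chain carbinol carbon.
Assumption: (+)-sparteine is taken as commercially available; the phosphine on copper in 15 and the diamine on lithium in 21 are not drawn in the SMILES.

**Route**

Step 1
Reactants: 1 but-3-yn-1-ol
Product: 3 penta-3,4-dien-1-ol, via propargylic amine 2 (not isolated)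
Conditions: (CH2O)n, CuI (0.5 equiv), i-Pr2NH, 1,4-dioxane, reflux
Reagents that add atoms: paraformaldehyde (formaldehyde unit), C=O
Why: Crabbé allene homologation, in which the copper acetylide undergoes a Mannich reaction to propargylic amine 2, which should fragment by intramolecular hydride transfer to the terminal allene while the free alcohol is tolerated.

Step 2
Reactants: 3 penta-3,4-dien-1-ol
Product: 4 5-iodopenta-1,2-diene
Conditions: I2, PPh3, imidazole, CH2Cl2, 0 °C to rt
Reagents that add atoms: iodine, II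
Why: Appel-type iodination, in which the primary alcohol is activated as an alkoxyphosphonium ion and displaced by iodide (SN2) without touching the allene.

Step 3
Reactants: 4 5-iodopenta-1,2-diene
Product: 5 (penta-3,4-dien-1-yl)triphenylphosphonium iodide
Conditions: PPh3, MeCN, reflux
Reagents that add atoms: triphenylphosphine, c1ccc(cc1)P(c1ccccc1)c1ccccc1
Why: Phosphonium salt formation by SN2 quaternisation of triphenylphosphine with the unhindered primary iodide.

Step 4
Reactants: 6 methyl (4S)-2,2-dimethyl-1,3-dioxolane-4-carboxylate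
Product: 7 (4S)-N-methoxy-N,2,2-trimethyl-1,3-dioxolane-4-carboxamide
Conditions: MeNHOMe·HCl, i-PrMgCl, THF, −20 °C
Reagents that add atoms: N,O-dimethylhydroxylamine hydrochloride, CNOC.Cl
Why: Weinreb amide formation by aminolysis of the ester with the magnesium amide, where short contact at low temperature should leave the α-stereocentre intact.

Step 5
Reactants: 7 (4S)-N-methoxy-N,2,2-trimethyl-1,3-dioxolane-4-carboxamide
Product: 8 1-[(4S)-2,2-dimethyl-1,3-dioxolan-4-yl]ethan-1-one
Conditions: MeMgBr, THF, 0 °C; aq. NH4Cl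
Reagents that add atoms: methylmagnesium bromide, C[Mg]Br
Why: Weinreb ketone synthesis, in which the stable magnesium chelate stops the Grignard addition at the ketone stage.

Step 6
Reactants: 5 (penta-3,4-dien-1-yl)triphenylphosphonium iodide; 8 1-[(4S)-2,2-dimethyl-1,3-dioxolan-4-yl]ethan-1-one
Product: 10 (4R)-4-[(2Z)-hepta-2,5,6-trien-2-yl]-2,2-dimethyl-1,3-dioxolane, via phosphorus ylide 9 (not isolated)
Conditions: KN(SiMe3)2, THF, −78 to 0 °C; then 8, −78 °C to rt
Reagents that add atoms: none
Why: Wittig olefination, in which the non-stabilised ylide and the α-alkoxy methyl ketone should combine under salt-free kinetic control to the (Z)-trisubstituted alkene (oxygen-bearing carbon cis to the new chain), and addition at −78 °C should keep the α-stereocentre from epimerising.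

Step 7
Reactants: 10 (4R)-4-[(2Z)-hepta-2,5,6-trien-2-yl]-2,2-dimethyl-1,3-dioxolane
Product: 11 (2R,3Z)-3-methylocta-3,6,7-triene-1,2-diol
Conditions: AcOH/H2O (4:1), rt
Reagents that add atoms: none
Why: Acid-catalysed acetal hydrolysis, mild enough that the allene and the allylic C–O bond should survive.

Step 8
Reactants: 11 (2R,3Z)-3-methylocta-3,6,7-triene-1,2-diol
Product: 12 (1S)-1-[(2R,3S)-3-(buta-2,3-dien-1-yl)-2-methyloxiran-2-yl]ethane-1,2-diol
Conditions: mCPBA (1.05 equiv), NaHCO3, CH2Cl2, −20 to 0 °C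
Reagents that add atoms: 3-chloroperbenzoic acid, OOC(=O)c1cccc(Cl)c1
Why: Hydroxyl-directed (Henbest) peracid epoxidation, in which the conformer that minimises A(1,3) strain between the carbinol substituents and the cis chain delivers the hydrogen-bonded peracid to one alkene face, so the threo epoxy alcohol should form and the less nucleophilic allene should be left alone.

Step 9
Reactants: 12 (1S)-1-[(2R,3S)-3-(buta-2,3-dien-1-yl)-2-methyloxiran-2-yl]ethane-1,2-diol
Product: 13 (2S,3S)-2-{(1S)-1,2-bis[(triethylsilyl)oxy]ethyl}-3-(buta-2,3-dien-1-yl)-2-methyloxirane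
Conditions: TESCl (2.5 equiv), imidazole, DMF, 0 °C to rt
Reagents that add atoms: chlorotriethylsilane, CC[Si](Cl)(CC)CC
Why: Silyl ether formation at both hydroxyls under imidazole catalysis, with no base strong enough to trigger Payne rearrangement.

Step 10
Reactants: 13 (2S,3S)-2-{(1S)-1,2-bis[(triethylsilyl)oxy]ethyl}-3-(buta-2,3-dien-1-yl)-2-methyloxirane
Product: 14 (2R)-2-[(2S,3S)-3-(buta-2,3-dien-1-yl)-2-methyloxiran-2-yl]-2-[(triethylsilyl)oxy]acetaldehyde
Conditions: (COCl)2, DMSO, CH2Cl2, −78 to −40 °C; Et3N, −78 to 0 °C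
Reagents that add atoms: none
Why: Swern oxidation, under which a primary triethylsilyl ether is cleaved by the chlorosulfonium reagent and oxidised directly to the aldehyde while the hindered secondary silyl ether survives, and the cold amine quench should limit epimerisation and epoxide opening.

Step 11
Reactants: 14 (2R)-2-[(2S,3S)-3-(buta-2,3-dien-1-yl)-2-methyloxiran-2-yl]-2-[(triethylsilyl)oxy]acetaldehyde
Product: 17 (1S,2S,3R,4S,6S)-1-methyl-4-[1-(4,4,5,5-tetramethyl-1,3,2-dioxaborolan-2-yl)ethenyl]-2-[(triethylsilyl)oxy]-7-oxabicyclo[4.1.0]heptan-3-ol, via allylcopper 15 (not isolated), via borate ester 16 (not isolated)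
Conditions: CuCl (10 mol %), PCy3 (12 mol %), NaOt-Bu (20 mol %), B2pin2 (1.2 equiv), THF, 0 °C to rt; then aq. NH4Cl
Reagents that add atoms: bis(pinacolato)diboron, CC1(C)OB(OC1(C)C)B1OC(C)(C)C(C)(C)O1
Why: The phosphine-ligated monovalent copper boryl formed from CuCl, NaOt-Bu and B2pin2 adds across the terminal C=C of the allene (boron to the central carbon) to give (Z)-2-boryl-allylcopper 15, whose γ-carbon (C1) attacks the tethered aldehyde (C6) through a closed six-membered transition state, and the copper alkoxide is turned over by B2pin2 to borate 16. The closest known reaction types are the copper-catalysed three-component coupling of allenes, B2pin2 and aldehydes and the copper-catalysed borylative cyclisation of allenes tethered to ketones. The cyclohexane is closed by a 6-exo-trig addition to the carbonyl group, with the oxirane already in place. C1 and C6 are set together, because the (Z)-allylcopper in a chair-like, cis-fused bicyclic transition state places the new C–O bond axial and the borylvinyl group equatorial, hence cis to each other. Their sense relative to C3–C5 should follow from the C5 silyloxy group, which prefers the pseudoaxial position on the forming epoxycyclohexane half-chair (away from the C4 methyl group, C–O anti to the carbonyl dipole), so that the new C6–O bond ends up trans to it and on the face of the oxirane oxygen. The step needs borylcupration of the allene in preference to the aldehyde and no enolisation of the α-silyloxy aldehyde towards the epoxide, which the phosphine ligand, the substoichiometric alkoxide and the low temperature should secure.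

Step 12
Reactants: 17 (1S,2S,3R,4S,6S)-1-methyl-4-[1-(4,4,5,5-tetramethyl-1,3,2-dioxaborolan-2-yl)ethenyl]-2-[(triethylsilyl)oxy]-7-oxabicyclo[4.1.0]heptan-3-ol
Product: 18 (1S,2S,3R,4S,6S)-1-methyl-4-[1-(4,4,5,5-tetramethyl-1,3,2-dioxaborolan-2-yl)ethenyl]-2,3-bis[(triethylsilyl)oxy]-7-oxabicyclo[4.1.0]heptane
Conditions: TESOTf, 2,6-lutidine, CH2Cl2, −78 °C
Reagents that add atoms: triethylsilyl trifluoromethanesulfonate, CC[Si](CC)(CC)OS(=O)(=O)C(F)(F)F
Why: Silyl ether formation with the reactive triflate and a hindered base, which should cap the hindered secondary alcohol so that no acidic proton or alkoxide sits next to boron in step 14.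

Step 13
Reactants: 19 4-methylpent-3-en-1-ol
Product: 20 4-methylpent-3-en-1-yl 2,4,6-tri(propan-2-yl)benzoate
Conditions: 2,4,6-triisopropylbenzoyl chloride, Et3N, DMAP (cat.), CH2Cl2, reflux
Reagents that add atoms: 2,4,6-triisopropylbenzoyl chloride, CC(C)c1cc(C(C)C)c(C(Cl)=O)c(C(C)C)c1
Why: DMAP-catalysed acylation of the primary alcohol to the hindered benzoate that serves as directing and leaving group in step 14.

Step 14
Reactants: 20 4-methylpent-3-en-1-yl 2,4,6-tri(propan-2-yl)benzoate; 18 (1S,2S,3R,4S,6S)-1-methyl-4-[1-(4,4,5,5-tetramethyl-1,3,2-dioxaborolan-2-yl)ethenyl]-2,3-bis[(triethylsilyl)oxy]-7-oxabicyclo[4.1.0]heptane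
Product: 24 (3S)-6-methyl-2-{(1S,3S,4R,5S,6S)-6-methyl-4,5-bis[(triethylsilyl)oxy]-7-oxabicyclo[4.1.0]heptan-3-yl}hepta-1,5-dien-3-ol, via lithiated benzoate 21 (not isolated), via boronate complex 22 (not isolated), via allylic boronic ester 23 (not isolated)
Conditions: 20 (1.5 equiv), s-BuLi (1.4 equiv), (+)-sparteine (1.5 equiv), Et2O, −78 °C; then 18, −78 to 35 °C; then NaOH, H2O2, THF/H2O, 0 °C
Reagents that add atoms: hydrogen peroxide, OO
Why: Lithiation–borylation (Hoppe deprotonation, then Matteson-type 1,2-metallate rearrangement), in which (+)-sparteine-controlled removal of one enantiotopic proton gives configurationally stable 21, boron of 18 is attacked with retention to give 22, antiperiplanar migration of the alkenyl group with inversion expels the benzoate to give 23, and oxidation with retention should deliver the (S)-carbinol at C8.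

Step 15
Reactants: 24 (3S)-6-methyl-2-{(1S,3S,4R,5S,6S)-6-methyl-4,5-bis[(triethylsilyl)oxy]-7-oxabicyclo[4.1.0]heptan-3-yl}hepta-1,5-dien-3-ol
Product: 25 (3S)-6-methyl-2-{(1S,3S,4R,5S,6S)-6-methyl-4,5-bis[(triethylsilyl)oxy]-7-oxabicyclo[4.1.0]heptan-3-yl}hepta-1,5-dien-3-yl acetate
Conditions: Ac2O, pyridine, DMAP (cat.), CH2Cl2, 0 °C to rt
Reagents that add atoms: acetic anhydride, CC(=O)OC(C)=O
Why: DMAP-catalysed acetylation of the only free (secondary allylic) alcohol.

Step 16
Reactants: 25 (3S)-6-methyl-2-{(1S,3S,4R,5S,6S)-6-methyl-4,5-bis[(triethylsilyl)oxy]-7-oxabicyclo[4.1.0]heptan-3-yl}hepta-1,5-dien-3-yl acetate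
Product: 26 (3S)-2-[(1S,3S,4R,5S,6R)-4,5-dihydroxy-6-methyl-7-oxabicyclo[4.1.0]heptan-3-yl]-6-methylhepta-1,5-dien-3-yl acetate
Conditions: HF·pyridine, excess pyridine, THF, 0 °C to rt
Reagents that add atoms: none
Why: Fluoride-mediated desilylation of both triethylsilyl ethers under buffered, non-basic conditions, which should avoid Payne rearrangement of the liberated epoxy alcohol and acyl migration.

Step 17
Reactants: 26 (3S)-2-[(1S,3S,4R,5S,6R)-4,5-dihydroxy-6-methyl-7-oxabicyclo[4.1.0]heptan-3-yl]-6-methylhepta-1,5-dien-3-yl acetate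
Product: 27 (1S,2S,3R,4S,6S)-4-[(3S)-3-(acetyloxy)-6-methylhepta-1,5-dien-2-yl]-1-methyl-7-oxabicyclo[4.1.0]heptane-2,3-diyl bis[(2Z)-2-methylbut-2-enoate] (target CNP0188566.1)
Conditions: angelic acid, 2,4,6-trichlorobenzoyl chloride, Et3N, toluene, rt; then 26, 80 °C
Reagents that add atoms: angelic acid, C/C=C(/C)C(=O)O
Why: Yamaguchi-type esterification through the mixed anhydride, run without DMAP to suppress isomerisation to the tiglate, which should acylate both secondary alcohols with the Z geometry retained.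

**Compound list**

1 | but-3-yn-1-ol | C#CCCO | starting material
2 | 5-[di(propan-2-yl)amino]pent-3-yn-1-ol (propargylic amine) | CC(C)N(CC#CCCO)C(C)C | intermediate
3 | penta-3,4-dien-1-ol | C=C=CCCO | intermediate
4 | 5-iodopenta-1,2-diene | C=C=CCCI | intermediate
5 | (penta-3,4-dien-1-yl)triphenylphosphonium iodide | C=C=CCC[P+](c1ccccc1)(c1ccccc1)c1ccccc1.[I-] | intermediate
6 | methyl (4S)-2,2-dimethyl-1,3-dioxolane-4-carboxylate | COC(=O)[C@@H]1COC(C)(C)O1 | starting material
7 | (4S)-N-methoxy-N,2,2-trimethyl-1,3-dioxolane-4-carboxamide | CON(C)C(=O)[C@@H]1COC(C)(C)O1 | intermediate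
8 | 1-[(4S)-2,2-dimethyl-1,3-dioxolan-4-yl]ethan-1-one | CC(=O)[C@@H]1COC(C)(C)O1 | intermediate
9 | (penta-3,4-dien-1-ylidene)triphenylphosphorane (ylide) | C=C=CCC=P(c1ccccc1)(c1ccccc1)c1ccccc1 | intermediate
10 | (4R)-4-[(2Z)-hepta-2,5,6-trien-2-yl]-2,2-dimethyl-1,3-dioxolane | C=C=CC/C=C(/C)[C@@H]1COC(C)(C)O1 | intermediate
11 | (2R,3Z)-3-methylocta-3,6,7-triene-1,2-diol | C=C=CC/C=C(/C)[C@@H](O)CO | intermediate
12 | (1S)-1-[(2R,3S)-3-(buta-2,3-dien-1-yl)-2-methyloxiran-2-yl]ethane-1,2-diol | C=C=CC[C@@H]1O[C@]1(C)[C@@H](O)CO | intermediate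
13 | (2S,3S)-2-{(1S)-1,2-bis[(triethylsilyl)oxy]ethyl}-3-(buta-2,3-dien-1-yl)-2-methyloxirane | C=C=CC[C@@H]1O[C@]1(C)[C@@H](O[Si](CC)(CC)CC)CO[Si](CC)(CC)CC | intermediate
14 | (2R)-2-[(2S,3S)-3-(buta-2,3-dien-1-yl)-2-methyloxiran-2-yl]-2-[(triethylsilyl)oxy]acetaldehyde | C=C=CC[C@@H]1O[C@]1(C)[C@@H](O[Si](CC)(CC)CC)C=O | intermediate
15 | (Z)-2-(pinacolboryl)allylcopper formed from 14 (copper on the terminal CH2, chain cis to CH2Cu) | [Cu]C/C(B1OC(C)(C)C(C)(C)O1)=C\C[C@@H]1O[C@]1(C)[C@@H](O[Si](CC)(CC)CC)C=O | intermediate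
16 | O-pinacolboryl ether of 17 (cyclised borate ester) | C=C(B1OC(C)(C)C(C)(C)O1)[C@@H]1C[C@@H]2O[C@]2(C)[C@@H](O[Si](CC)(CC)CC)[C@@H]1OB1OC(C)(C)C(C)(C)O1 | intermediate
17 | (1S,2S,3R,4S,6S)-1-methyl-4-[1-(4,4,5,5-tetramethyl-1,3,2-dioxaborolan-2-yl)ethenyl]-2-[(triethylsilyl)oxy]-7-oxabicyclo[4.1.0]heptan-3-ol | C=C(B1OC(C)(C)C(C)(C)O1)[C@@H]1C[C@@H]2O[C@]2(C)[C@@H](O[Si](CC)(CC)CC)[C@@H]1O | intermediate
18 | (1S,2S,3R,4S,6S)-1-methyl-4-[1-(4,4,5,5-tetramethyl-1,3,2-dioxaborolan-2-yl)ethenyl]-2,3-bis[(triethylsilyl)oxy]-7-oxabicyclo[4.1.0]heptane | C=C(B1OC(C)(C)C(C)(C)O1)[C@@H]1C[C@@H]2O[C@]2(C)[C@@H](O[Si](CC)(CC)CC)[C@@H]1O[Si](CC)(CC)CC | intermediate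
19 | 4-methylpent-3-en-1-ol | CC(C)=CCCO | starting material
20 | 4-methylpent-3-en-1-yl 2,4,6-tri(propan-2-yl)benzoate | CC(C)=CCCOC(=O)c1c(C(C)C)cc(C(C)C)cc1C(C)C | intermediate
21 | (1R)-1-lithio-4-methylpent-3-en-1-yl 2,4,6-tri(propan-2-yl)benzoate, (+)-sparteine complex | [Li][C@H](CC=C(C)C)OC(=O)c1c(C(C)C)cc(C(C)C)cc1C(C)C | intermediate
22 | lithium boronate (ate) complex of 18 and 21, boron bound with retention | [Li+].C=C([C@@H]1C[C@@H]2O[C@]2(C)[C@@H](O[Si](CC)(CC)CC)[C@@H]1O[Si](CC)(CC)CC)[B-]1(OC(C)(C)C(C)(C)O1)[C@H](CC=C(C)C)OC(=O)c1c(C(C)C)cc(C(C)C)cc1C(C)C | intermediate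
23 | 2-[(3S)-6-methyl-2-{(1S,3S,4R,5S,6S)-6-methyl-4,5-bis[(triethylsilyl)oxy]-7-oxabicyclo[4.1.0]heptan-3-yl}hepta-1,5-dien-3-yl]-4,4,5,5-tetramethyl-1,3,2-dioxaborolane | C=C([C@H](CC=C(C)C)B1OC(C)(C)C(C)(C)O1)[C@@H]1C[C@@H]2O[C@]2(C)[C@@H](O[Si](CC)(CC)CC)[C@@H]1O[Si](CC)(CC)CC | intermediate
24 | (3S)-6-methyl-2-{(1S,3S,4R,5S,6S)-6-methyl-4,5-bis[(triethylsilyl)oxy]-7-oxabicyclo[4.1.0]heptan-3-yl}hepta-1,5-dien-3-ol | C=C([C@H](CC=C(C)C)O)[C@@H]1C[C@@H]2O[C@]2(C)[C@@H](O[Si](CC)(CC)CC)[C@@H]1O[Si](CC)(CC)CC | intermediate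
25 | (3S)-6-methyl-2-{(1S,3S,4R,5S,6S)-6-methyl-4,5-bis[(triethylsilyl)oxy]-7-oxabicyclo[4.1.0]heptan-3-yl}hepta-1,5-dien-3-yl acetate | C=C([C@H](CC=C(C)C)OC(C)=O)[C@@H]1C[C@@H]2O[C@]2(C)[C@@H](O[Si](CC)(CC)CC)[C@@H]1O[Si](CC)(CC)CC | intermediate
26 | (3S)-2-[(1S,3S,4R,5S,6R)-4,5-dihydroxy-6-methyl-7-oxabicyclo[4.1.0]heptan-3-yl]-6-methylhepta-1,5-dien-3-yl acetate | C=C([C@H](CC=C(C)C)OC(C)=O)[C@@H]1C[C@@H]2O[C@]2(C)[C@@H](O)[C@@H]1O | intermediate
27 | (1S,2S,3R,4S,6S)-4-[(3S)-3-(acetyloxy)-6-methylhepta-1,5-dien-2-yl]-1-methyl-7-oxabicyclo[4.1.0]heptane-2,3-diyl bis[(2Z)-2-methylbut-2-enoate] | C=C([C@H](CC=C(C)C)OC(C)=O)[C@@H]1C[C@@H]2O[C@]2(C)[C@@H](OC(=O)/C(C)=C\C)[C@@H]1OC(=O)/C(C)=C\C | target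

**Count and risks**

Total step count: 17. Longest linear sequence: 14 steps (steps 1–3, 6–12, 14–17, starting from 1).

Steps most likely to fail:

1. Step 11. What may go wrong: borylation of the aldehyde carbonyl instead of the allene, alkoxide-triggered enolisation and opening of the epoxide, or insufficient facial selectivity in the ring closure. The fallback sets out from 14 and comes back at 18. It replaces the alkoxide-activated copper boryl by a base-free palladium–tin manifold. 14 would be treated with (Bu3Sn)2 and catalytic [(η3-C3H5)PdCl]2 in THF, so that distannylation of the terminal allene C=C is followed by intramolecular addition of the allylstannane to the aldehyde. This should give the O-tributylstannyl ether of the cis cyclohexanol F1, hydrolysed on work-up to the hydroxy alkenylstannane F2. Silylation (TESOTf, 2,6-lutidine) would give the bis-silyl alkenylstannane F3. Tin–lithium exchange (n-BuLi, THF, −78 °C) would give the alkenyllithium F4, which is quenched with 2-isopropoxy-4,4,5,5-tetramethyl-1,3,2-dioxaborolane to return 18.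

2. Step 14. What may go wrong: slow or reversible ate-complex formation at the hindered α-branched alkenyl boronate, or decomposition of the lithiated benzoate before 1,2-migration. The fallback sets out from 18 and comes back at 24. It builds the C7–C8 bond by acylation and sets C8 by reagent-controlled reduction. An anhydrous acyl Suzuki–Miyaura coupling (Pd(PPh3)4, Cs2CO3, toluene) of 18 with 4-methylpent-3-enoyl chloride F5 (from commercial 4-methylpent-3-enoic acid and oxalyl chloride) would give the cross-conjugated enone F6. Corey–Bakshi–Shibata reduction with the (R)-methyl oxazaborolidine and catecholborane at −78 °C, with the branched alkenyl group as the large substituent, should give the (S)-carbinol 24.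

3. Step 17. What may go wrong: incomplete acylation of the hindered C5 hydroxyl, Z to E isomerisation of the angeloyl unit on prolonged heating, or opening of the epoxide by chloride. The fallback sets out from 26 and comes back at 27. It constructs the Z-alkenes on the esters instead of transferring them. Both hydroxyls would be esterified (EDC·HCl, DMAP, CH2Cl2) with 2-[bis(2,2,2-trifluoroethoxy)phosphoryl]propanoic acid F7 (from mild saponification of its commercial methyl ester) to give the bis(phosphonate) ester F8. A double Still–Gennari olefination with acetaldehyde (KN(SiMe3)2, 18-crown-6, THF, −78 °C) should then give both (Z)-2-methylbut-2-enoates of 27.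

**Further compounds**

F1 | step 11 | O-tributylstannyl ether of the cis hydroxy alkenylstannane | C=C([Sn](CCCC)(CCCC)CCCC)[C@@H]1C[C@@H]2O[C@]2(C)[C@@H](O[Si](CC)(CC)CC)[C@@H]1O[Sn](CCCC)(CCCC)CCCC
F2 | step 11 | (1S,2S,3R,4R,6S)-1-methyl-4-[1-(tributylstannyl)ethenyl]-2-[(triethylsilyl)oxy]-7-oxabicyclo[4.1.0]heptan-3-ol | C=C([Sn](CCCC)(CCCC)CCCC)[C@@H]1C[C@@H]2O[C@]2(C)[C@@H](O[Si](CC)(CC)CC)[C@@H]1O
F3 | step 11 | (1S,2S,3R,4R,6S)-1-methyl-4-[1-(tributylstannyl)ethenyl]-2,3-bis[(triethylsilyl)oxy]-7-oxabicyclo[4.1.0]heptane | C=C([Sn](CCCC)(CCCC)CCCC)[C@@H]1C[C@@H]2O[C@]2(C)[C@@H](O[Si](CC)(CC)CC)[C@@H]1O[Si](CC)(CC)CC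
F4 | step 11 | alkenyllithium from F3 (lithium in place of tin) | [Li]C(=C)[C@@H]1C[C@@H]2O[C@]2(C)[C@@H](O[Si](CC)(CC)CC)[C@@H]1O[Si](CC)(CC)CC
F5 | step 14 | 4-methylpent-3-enoyl chloride | CC(C)=CCC(Cl)=O
F6 | step 14 | 6-methyl-2-{(1S,3S,4R,5S,6S)-6-methyl-4,5-bis[(triethylsilyl)oxy]-7-oxabicyclo[4.1.0]heptan-3-yl}hepta-1,5-dien-3-one | C=C(C(=O)CC=C(C)C)[C@@H]1C[C@@H]2O[C@]2(C)[C@@H](O[Si](CC)(CC)CC)[C@@H]1O[Si](CC)(CC)CC
F7 | step 17 | 2-[bis(2,2,2-trifluoroethoxy)phosphoryl]propanoic acid | CC(C(=O)O)P(=O)(OCC(F)(F)F)OCC(F)(F)F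
F8 | step 17 | bis{2-[bis(2,2,2-trifluoroethoxy)phosphoryl]propanoate} of diol 26 (phosphonate α-carbons as a mixture) | C=C([C@H](CC=C(C)C)OC(C)=O)[C@@H]1C[C@@H]2O[C@]2(C)[C@@H](OC(=O)C(C)P(=O)(OCC(F)(F)F)OCC(F)(F)F)[C@@H]1OC(=O)C(C)P(=O)(OCC(F)(F)F)OCC(F)(F)F
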